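**Strategy.** Ring C of the target (O1–C2–C3–C4(=O)–C4a=C8a) is a 2,3-dihydro-4-pyranone, the retron of a hetero-Diels–Alder reaction of an aldehyde with a 2-siloxy-1,3-diene. Because C4a=C8a also belongs to benzene ring A, ring A is carried as its 5,6-dihydro form, a cyclohexane-1,3-dione (carbonyls at C7 and C8a) that receives the C8 and C6 prenyl groups and the C4a acetyl group by enolate chemistry. Its tris(silyl enol ether) and 4-methoxybenzaldehyde combine under a catalyst made from Ti(OiPr)4 and (S)-BINOL, forming C2–C3 and O1–C8a, ring C and the C2 stereocentre in one operation. Dehydrogenation of ring A then gives the phenol.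

Key step: step 5

Remark: the prenyl-bearing ring carbon that becomes C6 is a stereocentre in the intermediates of steps 2 to 5 but not in the target, so it is left uncontrolled, both epimers are carried on, and step 6 removes it. 1,3-Dicarbonyl compounds are drawn in their keto forms, and flavanone numbering is used for ring positions from step 4 on.

**Step 1**
Reactants: 1 cyclohexane-1,3-dione; 2 prenyl bromide (1-bromo-3-methylbut-2-ene)
Product: 3 2-(3-methylbut-2-en-1-yl)cyclohexane-1,3-dione
Conditions: KOH (1.05 equiv), water, rt, 16 h; then aq. HCl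
Reagents that add atoms: none
Why: The potassium enolate of the cyclic β-diketone should be C-alkylated at the carbon between the carbonyls by the allylic bromide in water, where hydrogen bonding to the enolate oxygens disfavours O-alkylation (C-alkylation of a 1,3-diketone by nucleophilic substitution).

**Step 2**
Reactants: 3 2-(3-methylbut-2-en-1-yl)cyclohexane-1,3-dione; 2 prenyl bromide
Product: 5 2,4-bis(3-methylbut-2-en-1-yl)cyclohexane-1,3-dione (racemic), via dilithium dianion 4 (not isolated)
Conditions: LiN(iPr)2 (2.2 equiv), THF–DMPU, −78 → 0 °C; then 2 (1.0 equiv), −78 °C → rt; aq. HCl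
Reagents that add atoms: none
Why: A second deprotonation of the diketone enolate gives dianion 4, whose more basic γ-carbanion alone should react with the allylic bromide (γ-alkylation of a β-diketone dianion).

**Step 3**
Reactants: 5 2,4-bis(3-methylbut-2-en-1-yl)cyclohexane-1,3-dione; 6 N-methoxy-N-methylacetamide
Product: 8 4-acetyl-2,6-bis(3-methylbut-2-en-1-yl)cyclohexane-1,3-dione (mixture of stereoisomers and enol tautomers), via dilithium dianion 7 (not isolated)
Conditions: LiN(iPr)2 (2.2 equiv), THF, −78 → 0 °C; then 6 (1.1 equiv), −78 → 0 °C; aq. HCl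
Reagents that add atoms: none
Why: The second deprotonation of 5 should take place at the unsubstituted ring CH2 and not at the prenyl-bearing CH, and the carbanion is acylated by the N-methoxy-N-methylamide through a chelated tetrahedral adduct that collapses only on work-up, so the acidic triketone cannot quench the dianion (γ-acylation of a β-diketone dianion).

**Step 4**
Reactants: 8 4-acetyl-2,6-bis(3-methylbut-2-en-1-yl)cyclohexane-1,3-dione
Product: 11 1-[1-(trimethylsilyloxy)ethenyl]-3,5-bis(3-methylbut-2-en-1-yl)-2,4-bis(trimethylsilyloxy)cyclohexa-1,3-diene, via bis(trimethylsilyl) dienol ether 9 (not isolated), via lithium enolate 10 (not isolated)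
Conditions: TMSCl (3.5 equiv), Et3N (2.5 equiv), THF, rt, 24 h; filtration under argon; then LiN(iPr)2 (1.2 equiv), −78 °C (TMSCl still present); pentane, filtration, concentration; used crude
Reagents that add atoms: chlorotrimethylsilane, C[Si](C)(C)Cl
Why: TMSCl/Et3N silylates both enolic oxygens and leaves the acetyl CH3 as the only α-position, which LiN(iPr)2 deprotonates kinetically and TMSCl traps on oxygen (two-stage preparation of a 1,3-bis(silyl enol ether) from a cyclic 2-acetyl ketone, extended here by one enol ether).

**Step 5**
Reactants: 11 the tris(trimethylsilyloxy) triene; 12 4-methoxybenzaldehyde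
Product: 14 (2S)-7-hydroxy-2-(4-methoxyphenyl)-6,8-bis(3-methylbut-2-en-1-yl)-2,3,5,6-tetrahydro-4H-chromen-4-one (both C6 epimers), via silylated aldol adduct 13 (not isolated)
Conditions: (S)-BINOL (20 mol %), Ti(OiPr)4 (20 mol %), 4 Å molecular sieves, THF, −78 → −20 °C; then TFA, wet CH2Cl2, 0 °C, short contact time
Reagents that add atoms: none
Why: The Lewis acid formed from Ti(OiPr)4 and (S)-BINOL activates 12, and the unsubstituted terminal CH2 of triene 11 adds to the Si face of the aldehyde with silyl transfer (Mukaiyama aldol of a 1,3-bis(siloxy)diene, forming C2–C3 and giving 13); TFA then frees the C2 oxygen, which adds to C8a of the β-siloxy enone and expels trimethylsilanol (forming O1–C8a and restoring C4a=C8a), while the C7 silyl ether is hydrolysed. The whole is a formal hetero-Diels–Alder reaction of a 2-siloxy-1,3-diene with an aldehyde, and its closest known relative is the dihydropyranone synthesis from 1-oxygenated 3-siloxydienes and aryl aldehydes under Ti(OiPr)4–BINOL catalysis with acid work-up. Ring C closes in a 6-endo-trig conjugate addition–elimination. The C2 stereocentre is set by the catalyst alone: by analogy with additions of allyl and siloxydiene nucleophiles to aryl aldehydes, (S)-BINOL is expected to direct attack to the Si face, which gives 2S, and if a first run shows the opposite sense of induction, (R)-BINOL is used instead. Site selectivity is needed among three nucleophilic carbons of the triene and is secured because only the terminal CH2 is unsubstituted, the ring positions C4a and C8 being fully substituted. The racemic C6 centre is remote from the reacting terminus, so 14 should form as two C6 epimers of the same C2 configuration that converge in step 6.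

**Step 6**
Reactants: 14 the (2S)-5,6-dihydroflavanone
Product: 15 the target, (2S)-7-hydroxy-2-(4-methoxyphenyl)-6,8-bis(3-methylbut-2-en-1-yl)-2,3-dihydro-4H-chromen-4-one
Conditions: DDQ (1.05 equiv), dry 1,4-dioxane, 0 °C → rt
Reagents that add atoms: none
Why: DDQ should abstract hydride from C5 to give a cyclohexadienyl cation stabilised by the C7 hydroxyl and O1, which loses the C6 proton, so the dihydro ring becomes benzene ring A (quinone dehydrogenation of a dihydroarene) while C2 is not touched and both C6 epimers give the same product.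

**Compound list**
1 | cyclohexane-1,3-dione | O=C1CCCC(=O)C1 | starting material
2 | prenyl bromide (1-bromo-3-methylbut-2-ene) | CC(C)=CCBr | starting material
3 | 2-(3-methylbut-2-en-1-yl)cyclohexane-1,3-dione | CC(C)=CCC1C(=O)CCCC1=O | intermediate
4 | dilithium dianion of 3 (bis-enolate form) | CC(C)=CCC1=C(O[Li])CCC=C1O[Li] | intermediate
5 | 2,4-bis(3-methylbut-2-en-1-yl)cyclohexane-1,3-dione (racemic) | CC(C)=CCC1C(=O)CCC(CC=C(C)C)C1=O | intermediate
6 | N-methoxy-N-methylacetamide | CC(=O)N(C)OC | starting material
7 | dilithium dianion of 5 (bis-enolate form) | CC(C)=CCC1CC=C(O[Li])C(CC=C(C)C)=C1O[Li] | intermediate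
8 | 4-acetyl-2,6-bis(3-methylbut-2-en-1-yl)cyclohexane-1,3-dione | CC(=O)C1CC(CC=C(C)C)C(=O)C(CC=C(C)C)C1=O | intermediate
9 | 1-[3,5-bis(3-methylbut-2-en-1-yl)-2,4-bis(trimethylsilyloxy)cyclohexa-1,3-dien-1-yl]ethan-1-one | CC(=O)C1=C(O[Si](C)(C)C)C(CC=C(C)C)=C(O[Si](C)(C)C)C(CC=C(C)C)C1 | intermediate
10 | lithium enolate of 9 (at the acetyl group) | C=C(O[Li])C1=C(O[Si](C)(C)C)C(CC=C(C)C)=C(O[Si](C)(C)C)C(CC=C(C)C)C1 | intermediate
11 | 1-[1-(trimethylsilyloxy)ethenyl]-3,5-bis(3-methylbut-2-en-1-yl)-2,4-bis(trimethylsilyloxy)cyclohexa-1,3-diene | C=C(O[Si](C)(C)C)C1=C(O[Si](C)(C)C)C(CC=C(C)C)=C(O[Si](C)(C)C)C(CC=C(C)C)C1 | intermediate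
12 | 4-methoxybenzaldehyde | COc1ccc(C=O)cc1 | starting material
13 | (3S)-3-(4-methoxyphenyl)-1-[3,5-bis(3-methylbut-2-en-1-yl)-2,4-bis(trimethylsilyloxy)cyclohexa-1,3-dien-1-yl]-3-(trimethylsilyloxy)propan-1-one | COc1ccc([C@@H](O[Si](C)(C)C)CC(=O)C2=C(O[Si](C)(C)C)C(CC=C(C)C)=C(O[Si](C)(C)C)C(CC=C(C)C)C2)cc1 | intermediate
14 | (2S)-7-hydroxy-2-(4-methoxyphenyl)-6,8-bis(3-methylbut-2-en-1-yl)-2,3,5,6-tetrahydro-4H-chromen-4-one (C6 epimers) | COc1ccc([C@@H]2CC(=O)C3=C(O2)C(CC=C(C)C)=C(O)C(CC=C(C)C)C3)cc1 | intermediate
15 | (2S)-7-hydroxy-2-(4-methoxyphenyl)-6,8-bis(3-methylbut-2-en-1-yl)-2,3-dihydro-4H-chromen-4-one, the target flavanone | COc1ccc([C@@H]2CC(=O)c3cc(CC=C(C)C)c(O)c(CC=C(C)C)c3O2)cc1 | target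

**Step count and risks**
Total steps: 6. Longest linear sequence: 6.

Steps most likely to fail:

1. Step 5. The chiral Lewis acid may discriminate the aldehyde faces poorly or turn over slowly with this bulky triene, and the acid stage may dehydrate or ionise the p-methoxybenzylic carbinol before ring closure. The fallback sets out from 9 and comes back at 14, forming the two bonds in two operations under reagent control. Compound 9, taken by concentrating the filtrate of step 4 before the base is added, is enolised with diisopinocampheylboron chloride, (Ipc)2BCl (the antipode that directs the enolate to the Si face of the aldehyde), and Et3N in Et2O at −78 °C. The boron enolate adds to 12 through a closed six-membered transition state, and non-oxidative work-up with diethanolamine should give (3S)-3-hydroxy-3-(4-methoxyphenyl)-1-[3,5-bis(3-methylbut-2-en-1-yl)-2,4-bis(trimethylsilyloxy)cyclohexa-1,3-dien-1-yl]propan-1-one F1. Brief treatment of F1 with TFA in wet CH2Cl2 at 0 °C should close ring C by addition of the hydroxyl to C8a and loss of silanol, giving 14.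

2. Step 6. The oxidant may not stop at the arene: the freed ortho-prenylphenol can be oxidised further with cyclisation onto a prenyl group, or C2–C3 can be dehydrogenated. The fallback sets out from 14 and comes back at 15, masking the oxygen before the oxidation. Compound 14 is acetylated (Ac2O, pyridine, DMAP, CH2Cl2, 0 °C) to the dienyl acetate (2S)-7-acetoxy-2-(4-methoxyphenyl)-6,8-bis(3-methylbut-2-en-1-yl)-2,3,5,6-tetrahydro-4H-chromen-4-one F2. DDQ in toluene (rt → 50 °C) should then give the aryl acetate (2S)-7-acetoxy-2-(4-methoxyphenyl)-6,8-bis(3-methylbut-2-en-1-yl)-2,3-dihydro-4H-chromen-4-one F3, which cannot form a quinone methide. NH4OAc in aqueous MeOH at rt should cleave the aryl acetate to 15 without base-induced opening of ring C.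

3. Step 3. The dianion may be quenched by proton transfer from the enolisable amide, may be acylated on oxygen, or may form in part at the prenyl-bearing carbon. The fallback sets out from 5 and comes back at 8, replacing acyl transfer by aldol addition and oxidation. It answers the first two failure modes but not deprotonation at the wrong carbon, since it uses the same dianion. Dianion 7 is generated as in step 3 and trapped at −78 °C with acetaldehyde, an electrophile that adds faster than it is deprotonated at this temperature, to give 4-(1-hydroxyethyl)-2,6-bis(3-methylbut-2-en-1-yl)cyclohexane-1,3-dione F4. Oxidation of the secondary alcohol with Dess–Martin periodinane (NaHCO3, CH2Cl2, 0 °C) should give 8.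

**Further compounds**
F1 | step 5 | (3S)-3-hydroxy-3-(4-methoxyphenyl)-1-[3,5-bis(3-methylbut-2-en-1-yl)-2,4-bis(trimethylsilyloxy)cyclohexa-1,3-dien-1-yl]propan-1-one | COc1ccc([C@@H](O)CC(=O)C2=C(O[Si](C)(C)C)C(CC=C(C)C)=C(O[Si](C)(C)C)C(CC=C(C)C)C2)cc1
F2 | step 6 | (2S)-7-acetoxy-2-(4-methoxyphenyl)-6,8-bis(3-methylbut-2-en-1-yl)-2,3,5,6-tetrahydro-4H-chromen-4-one | COc1ccc([C@@H]2CC(=O)C3=C(O2)C(CC=C(C)C)=C(OC(C)=O)C(CC=C(C)C)C3)cc1
F3 | step 6 | (2S)-7-acetoxy-2-(4-methoxyphenyl)-6,8-bis(3-methylbut-2-en-1-yl)-2,3-dihydro-4H-chromen-4-one | COc1ccc([C@@H]2CC(=O)c3cc(CC=C(C)C)c(OC(C)=O)c(CC=C(C)C)c3O2)cc1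
F4 | step 3 | 4-(1-hydroxyethyl)-2,6-bis(3-methylbut-2-en-1-yl)cyclohexane-1,3-dione | CC(O)C1CC(CC=C(C)C)C(=O)C(CC=C(C)C)C1=O
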